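- I started from a ratio of 1.61, the selectivity factor of partner over substrate for reagent, and the decision for the next run hung on it: change the order of addition, or charge more reagent.

    crystals ⇌ target, rate k1*(cs1 - [target]) while solid is left; crystals form when [target] > cs1 (cs1 = 2.9 mM, k1 = 1.2 min⁻¹)
    reagent + partner → second intermediate (k2 = 1.0 M⁻¹ min⁻¹, Ea2 = 71.0 kJ mol⁻¹)
    substrate + reagent → open intermediate (k3 = 0.62 M⁻¹ min⁻¹, Ea3 = 57.0 kJ mol⁻¹)
    2 second intermediate → homo product (k4 = 1.0 M⁻¹ min⁻¹, Ea4 = 85.0 kJ mol⁻¹)
    reagent + protic impurity → quenched reagent (k5 = 0.62 M⁻¹ min⁻¹, Ea5 = 91.0 kJ mol⁻¹)
    open intermediate + second intermediate → target (k6 = 78 M⁻¹ min⁻¹, Ea6 = 75.0 kJ mol⁻¹)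
    (constants at 100 °C)

in all of them: substrate 45 mM; protic impurity 45.0 mM; time 40 min

| run | partner | reagent | temperature | remark |
|---|---|---|---|---|
| zeta | 1.80 equiv | 1.50 equiv (fed, over 30 min) | 100 °C | all else is in the flask from the start; the feed brings no volume worth counting |
| alpha | 1.80 equiv (fed, over 30 min) | 1.50 equiv |  | the addition at 60 °C, then warmed to 100 °C; the feed brings no volume worth counting |
| gamma | 1.80 equiv | 1.50 equiv | 100 °C | everything together at the start |
| delta | 1.80 equiv (fed, over 3.0 min) | 1.50 equiv | 100 °C | all else is in the flask from the start; the feed brings no volume worth counting |

- for target the crystals are counted in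
- a step written with two of one species runs at k times the square of its concentration and takes two of it each time
- as a solid, counted per litre of solution: crystals
- the list of constants is for 100 °C, to be carried to other temperatures by the activation energies

- which flask leads in amount of target, in percent of the substrate charged ("all alike" within 1.5 percentage points) (zeta / alpha / gamma / delta / all alike)
- how much target is there at the end, in percent of the substrate charged: zeta
- how much target is there at the end, in percent of the substrate charged: alpha
- how much target is there at the end, in percent of the substrate charged: gamma
- how much target is there at the end, in percent of the substrate charged: delta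

- Reagent had three takers, each first order in reagent, so I divided their rates and reagent and time dropped out, however reagent went in.
- With x the fraction of substrate left, that integration gave partner left as x to the power 1.61, and protic impurity left as x itself, since 0.62 M⁻¹ min⁻¹ equals 0.62 M⁻¹ min⁻¹; both hold at one temperature with partner present from the start.
- I counted each captured substrate as target, since the coupling constant of 78 M⁻¹ min⁻¹ stood far above 0.62 M⁻¹ min⁻¹.
- The balance for spent reagent, in fractions of the substrate charge, then read: 1.50 equiv equals c, plus 1.00 times c for protic impurity, plus 1.80 equiv times one minus (one minus c) to the power 1.61.
- A straight-line start gave 30.6%, and one Newton step gave the capture fraction, the share of substrate taken when reagent is spent, 32.6%.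
- Reagent's lifetime against the charge was 7.31 min, so I placed gamma, with 40 min against that lifetime, just under the capture fraction, and zeta further under it, since it had 10.0 min after its feed.
- Delta's partner feed of 3.0 min was shorter than that lifetime, so I expected a small lift above the capture fraction, and I decided to raise the reagent charge and leave the order alone.
- The forecast put delta first, with 28.5% for zeta, 27% for alpha, 31.5% for gamma and 33.5% for delta, holding that “the yield is set by how much reagent the substrate captures against partner and protic impurity”.
- The simulation gave 28.1% for zeta, 27.3% for alpha, 31.7% for gamma and 33.8% for delta, and delta led.
- Gamma held 32.6% target after 400 min against my capture fraction of 32.6%, and in delta partner was using reagent 2.5 times as fast as substrate after 40.0 min, which is 1.61 times partner over substrate, 2.48. For the neighbour of delta with 2.50 equiv of reagent, the same balance, which takes reagent as spent and partner as present from the start, gave from a start of 51.0% a capture fraction of 57.4%, and that flask, its partner fed over 3.0 min, held 55.3% target after 40.0 min with 6.45% of its reagent charge left.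

The numbers were set for the occasion; what happens was integrated by code.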